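**Strategy.** The eleven-membered carbocycle is made by deleting one sulfur atom from a twelve-membered cyclic sulfone (ring atoms numbered C1, the quaternary carbon, to C11 through the E alkene). A Ramberg–Bäcklund contraction joins C2 and C3 and creates the isolated E C2=C3 alkene, the one flanked by the quaternary C1 and the carbinol C4, where two methylene groups can be bridged by sulfur without touching a stereocentre. The precursor thiacycle already carries the C5–C6 epoxide, the C4 oxygen, the C9=C10 alkene and the side chain. It is closed by thiolate opening of a terminal epoxide after a Horner–Wadsworth–Emmons union of a geraniol-derived quaternary aldehyde with an epoxy phosphonate.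

Key step: step 25

Remark on locants: C4 = ester carbinol, C5/C6 = epoxide, C9 = carbon bearing CH2OH, C12–C17 = side chain on C1 with C14 the carbinol; "as in the target" means the spatial arrangement shown in the SMILES (CIP letters change with the substituents).
Remark on chemistry: the epoxy silyl ether rearrangement (step 3) is assumed to go with anti migration (inversion at the migration terminus), and the L-fructose-derived Shi ketone is assumed to give the (S)-epoxide in step 5; if either sense is opposite, the other tartrate or ketone enantiomer is used.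
Remark on purity: the two fragments are each expected to be enantio-enriched but not enantiopure, so minor diastereomers formed at step 19 should be removed at the macrocycle stage.

**Fragment A (C1, C2, C10–C17)**

Step 1
Reactants: 1 geraniol
Product: 2 (2R,3R)-2,3-epoxygeraniol
Conditions: Ti(Oi-Pr)4 (5 mol %), D-(−)-diethyl tartrate (7 mol %), t-BuOOH, 4 Å MS, CH2Cl2, −20 °C
Reagents that add atoms: tert-butyl hydroperoxide CC(C)(C)OO
Why: Sharpless asymmetric epoxidation of an allylic alcohol, in which the D-(−)-tartrate titanium catalyst should deliver oxygen to the face that gives the (2R,3R)-epoxide and so fixes the carbon that becomes the quaternary C1.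

Step 2
Reactants: 2 (2R,3R)-2,3-epoxygeraniol
Product: 3 tert-butyldimethylsilyl ether of 2
Conditions: TBSCl, imidazole, DMF, 0 °C to rt
Reagents that add atoms: tert-butyldimethylsilyl chloride CC(C)(C)[Si](C)(C)Cl
Why: Standard silylation of a primary alcohol, which installs the silyloxymethyl group that migrates in the next step.

Step 3
Reactants: 3 epoxy silyl ether
Product: 4 (2R)-2-[(tert-butyldimethylsilyloxy)methyl]-2,6-dimethylhept-5-enal
Conditions: MeAl(OC6H2-4-Br-2,6-t-Bu2)2 (promoter, 0.2–2 equiv), CH2Cl2, −78 °C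
Reagents that add atoms: none
Why: Lewis-acid-promoted semipinacol-type rearrangement of a 2,3-epoxy silyl ether, in which the bulky aluminium phenoxide ionises the tertiary C–O bond and the silyloxymethyl group migrates anti to it, so the epoxide carbon becomes the all-carbon quaternary centre with inversion and the neighbouring carbon becomes the aldehyde.

Step 4
Reactants: 4 quaternary aldehyde
Product: 6 (3S)-3-[(tert-butyldimethylsilyloxy)methyl]-1,1-dimethoxy-3,7-dimethyloct-6-ene, via methyl enol ether 5 (not isolated)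
Conditions: MeOCH2PPh3Cl, KN(SiMe3)2, THF, 0 °C to rt; then PPTS, MeOH, rt
Reagents that add atoms: (methoxymethyl)triphenylphosphonium chloride COC[P+](c1ccccc1)(c1ccccc1)c1ccccc1.[Cl-]; methanol CO
Why: Wittig methoxymethylenation adds C10 to the hindered aldehyde and acid-catalysed addition of methanol to the enol ether gives the dimethyl acetal that masks C10 during the next oxidations, with no stereocentre touched.

Step 5
Reactants: 6 dimethyl acetal
Product: 7 (S)-epoxide of the C14=C15 alkene of 6
Conditions: L-fructose-derived Shi ketone (30 mol %), Oxone (2KHSO5·KHSO4·K2SO4), K2CO3, Bu4NHSO4, MeCN/CH2(OMe)2/aq. Na2B4O7 buffer, 0 °C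
Reagents that add atoms: potassium peroxymonosulfate (Oxone) [K+].[O-]S(=O)(=O)OO
Why: Shi asymmetric epoxidation, in which the chiral dioxirane attacks the only electron-rich trisubstituted alkene through a spiro transition state and should set the (S) configuration of the future carbinol C14.

Step 6
Reactants: 7 epoxide
Product: 8 (S)-allylic alcohol with the isopropenyl group (C14–OH)
Conditions: Et2Al(NC9H18) (diethylaluminium 2,2,6,6-tetramethylpiperidide, from LiNC9H18 and Et2AlCl), toluene, 0 °C
Reagents that add atoms: none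
Why: Base-mediated isomerisation of a trisubstituted epoxide to an allylic alcohol by syn β-elimination on aluminium, in which a methyl proton is removed so the C14–O bond and its (S) configuration stay untouched.

Step 7
Reactants: 8 allylic alcohol
Product: 9 C14 triisopropylsilyl ether
Conditions: TIPSOTf, 2,6-lutidine, CH2Cl2, −78 to 0 °C
Reagents that add atoms: triisopropylsilyl triflate CC(C)[Si](C(C)C)(C(C)C)OS(=O)(=O)C(F)(F)F
Why: Silylation of a secondary alcohol with a silyl triflate, using a bulky group that should outlast the primary tert-butyldimethylsilyl ether.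

Step 8
Reactants: 9 bis-silyl ether
Product: 10 primary (C2) alcohol
Conditions: Bu4NF (1.1 equiv), THF, 0 °C
Reagents that add atoms: none
Why: Fluoride-mediated desilylation, expected to be selective for the primary tert-butyldimethylsilyl ether over the hindered secondary triisopropylsilyl ether.

Step 9
Reactants: 10 primary alcohol
Product: 12 C2 thioacetate, via neopentyl triflate 11 (not isolated)
Conditions: Tf2O, pyridine, CH2Cl2, −78 to −20 °C; then KSC(O)CH3, DMF, −20 °C to rt
Reagents that add atoms: potassium thioacetate CC(=O)[S-].[K+]; triflic anhydride O=S(=O)(OS(=O)(=O)C(F)(F)F)C(F)(F)F (its CF3SO2 group is present only in 11)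
Why: Sulfonylation followed by SN2 displacement, in which the triflate is reactive enough for the neopentyl-type carbon and the small, strongly nucleophilic thioacetate should displace it before the acetal oxygen can take part.

Step 10
Reactants: 12 thioacetate acetal
Product: 13 fragment A aldehyde (C10 aldehyde, C2 thioacetate, C14 silyl ether)
Conditions: PPTS, acetone/H2O (10:1), 45 °C
Reagents that add atoms: water O
Why: Acid-catalysed acetal hydrolysis, mild enough for the thioester, the silyl ether and the alkene.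

**Fragment B (C3–C9)**

Step 11
Reactants: 14 (4-carboxybutyl)triphenylphosphonium bromide; 15 1-(tert-butyldimethylsilyloxy)propan-2-one
Product: 16 (Z)-7-(tert-butyldimethylsilyloxy)-6-methylhept-5-enoic acid
Conditions: NaN(SiMe3)2 (2.1 equiv), THF, −78 °C to rt; aq. HCl work-up
Reagents that add atoms: none
Why: Wittig olefination of an α-silyloxy ketone with a non-stabilised ylide, a reaction type that places the oxygen-bearing carbon cis to the ylide chain and so gives the Z alkene needed for the cis-epoxide.

Step 12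
Reactants: 16 silyloxy acid
Product: 17 methyl (Z)-7-hydroxy-6-methylhept-5-enoate
Conditions: HCl in MeOH (about 0.3 M), 0 °C to rt
Reagents that add atoms: methanol CO
Why: Fischer esterification with concurrent acidic methanolysis of the primary silyl ether.

Step 13
Reactants: 17 Z-allylic alcohol
Product: 18 methyl 4-[(2S,3R)-3-(hydroxymethyl)-3-methyloxiran-2-yl]butanoate
Conditions: Ti(Oi-Pr)4, D-(−)-diethyl tartrate, t-BuOOH, 4 Å MS, CH2Cl2, −20 °C
Reagents that add atoms: tert-butyl hydroperoxide CC(C)(C)OO
Why: Sharpless asymmetric epoxidation, stereospecific for the Z alkene (C4 and C7 cis on the oxirane) with the D-(−)-tartrate catalyst setting C5 and C6 by reagent control.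

Step 14
Reactants: 18 epoxy alcohol
Product: 19 methyl 4-[(2S,3S)-3-formyl-3-methyloxiran-2-yl]butanoate
Conditions: Dess–Martin periodinane, NaHCO3, CH2Cl2, 0 °C to rt
Reagents that add atoms: none
Why: Dess–Martin oxidation of a primary alcohol to a non-enolisable epoxy aldehyde under buffered conditions that spare the epoxide.

Step 15
Reactants: 19 epoxy aldehyde
Product: 20 chlorohydrin (both C4 epimers)
Conditions: ICH2Cl, MeLi·LiBr, THF, −78 °C; AcOH quench at −78 °C
Reagents that add atoms: chloroiodomethane ClCI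
Why: Addition of chloromethyllithium, made in the flask by iodine–lithium exchange, to the aldehyde, which is faster than addition to the ester; the carbinol configuration does not matter because it is erased in the next step.

Step 16
Reactants: 20 chlorohydrin mixture
Product: 21 α-chloro α′,β′-epoxy ketone
Conditions: Dess–Martin periodinane, NaHCO3, CH2Cl2, rt
Reagents that add atoms: none
Why: Dess–Martin oxidation converges both epimers on one ketone.

Step 17
Reactants: 21 chloro epoxy ketone
Product: 23 methyl 4-[(2S,3S)-3-methyl-3-[(2R)-oxiran-2-yl]oxiran-2-yl]butanoate, via erythro chlorohydrin 22 (not isolated)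
Conditions: Zn(BH4)2, Et2O, −20 °C; then K2CO3, MeOH, 0 °C to rt
Reagents that add atoms: none
Why: Chelation-controlled reduction of an α,β-epoxy ketone, in which zinc bridges the carbonyl and epoxide oxygens and hydride attacks the face away from the C6–C7 arm to give the erythro carbinol (C4 as in the target), followed by Williamson-type closure of the chlorohydrin to the terminal epoxide with retention at C4.

Step 18
Reactants: 23 bis-epoxide ester
Product: 25 α-phosphono ester (C9 epimers), via phosphonite 24 (not isolated)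
Conditions: LiN(i-Pr)2 (1.1 equiv), THF, −78 °C; ClP(OEt)2, −78 °C to rt; then 30% H2O2, 0 °C
Reagents that add atoms: diethyl chlorophosphite CCOP(Cl)OCC; hydrogen peroxide OO
Why: C-phosphinylation of an ester enolate with a soft trivalent phosphorus electrophile, followed by oxidation to the phosphonate, puts the Horner–Wadsworth–Emmons handle on C9 without touching the epoxides.

**Union, ring closure, contraction, end game**

Step 19
Reactants: 13 fragment A aldehyde; 25 phosphonate
Product: 26 (E)-enoate (C9=C10 with C8 and C11 cis and the ester trans to C11)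
Conditions: LiCl, i-Pr2NEt, MeCN, rt
Reagents that add atoms: none
Why: Horner–Wadsworth–Emmons olefination under mild lithium chloride and amine conditions, which favours the E trisubstituted enoate and leaves the thioacetate intact.

Step 20
Reactants: 26 enoate thioacetate
Product: 27 allylic alcohol with free C2 thiol
Conditions: i-Bu2AlH (6 equiv), CH2Cl2, −78 °C, substrate added to the hydride; Rochelle salt (KNaC4H4O6) work-up under argon
Reagents that add atoms: none
Why: Hydride reduction of the enoate to the allylic alcohol with concurrent reductive cleavage of the thioester, run by inverse addition so that the Michael acceptor is gone before a thiolate can add to it.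

Step 21
Reactants: 27 mercapto bis-epoxide
Product: 28 twelve-membered hydroxy sulfide (S between C2 and C3, C4–OH)
Conditions: Cs2CO3 (0.5 equiv), degassed DMF/MeOH (9:1), 1 mM, syringe-pump addition, rt
Reagents that add atoms: none
Why: Macrocyclisation by intramolecular thiolate opening of the terminal epoxide at its unhindered CH2 (C3), which frees the C4 hydroxyl with the configuration set in step 17, while the trisubstituted epoxide is too hindered to react.

Step 22
Reactants: 28 macrocyclic diol
Product: 29 primary tert-butyldimethylsilyl ether (C9–CH2OTBS)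
Conditions: TBSCl, imidazole, CH2Cl2, 0 °C
Reagents that add atoms: tert-butyldimethylsilyl chloride CC(C)(C)[Si](C)(C)Cl
Why: Selective silylation of the primary allylic alcohol over the hindered secondary C4 alcohol.

Step 23
Reactants: 29 C4 alcohol
Product: 30 C4 p-methoxybenzyl ether
Conditions: NaH, 4-methoxybenzyl chloride, Bu4NI (cat.), THF/DMF, 0 °C to rt
Reagents that add atoms: 4-methoxybenzyl chloride COc1ccc(CCl)cc1
Why: Williamson etherification, safe here because Payne migration of the alkoxide would need SN2 attack at the fully substituted C5.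

Step 24
Reactants: 30 sulfide
Product: 31 twelve-membered sulfone
Conditions: n-Pr4N[RuO4] (10 mol %), N-methylmorpholine N-oxide (3 equiv), 4 Å MS, MeCN, 40 °C
Reagents that add atoms: N-methylmorpholine N-oxide C[N+]1([O-])CCOCC1
Why: Perruthenate-catalysed oxidation of a sulfide to the sulfone under neutral conditions that spare the alkenes, the epoxide and the ethers.

Step 25
Reactants: 31 twelve-membered sulfone
Product: 34 eleven-membered triene with E C2=C3, via α-bromo sulfone 32 (not isolated), via episulfone 33 (not isolated)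
Conditions: CBr2F2, KOH/Al2O3, t-BuOH/CH2Cl2, 0 °C to rt
Reagents that add atoms: dibromodifluoromethane FC(F)(Br)Br (its bromine is present only in 32)
Why: Ramberg–Bäcklund reaction with halogenation in the flask: KOH/Al2O3 deprotonates the sulfone, the carbanion takes bromine from CBr2F2 to give 32, a second deprotonation on the other α-carbon and 3-exo-tet displacement of bromide give the thiirane 1,1-dioxide 33, and loss of SO2 leaves the C2=C3 alkene, so the twelve-membered ring contracts to the eleven-membered carbocycle. The closest known reactions are Ramberg–Bäcklund contractions of medium-ring and macrocyclic sulfones to cycloalkenes and of β-alkoxy sulfones to alkenes with the alkoxy group kept. The only ring closed is the transient three-membered episulfone (3-exo-tet); no stereocentre is created, and the alkene geometry follows from the episulfone, whose α-sulfonyl positions epimerise under the strongly basic conditions to the trans isomer that keeps the quaternary C1 and the branched C4 apart, so the E alkene is expected. The step needs bromination and 1,3-elimination to outrun E1cB loss of the C4 ether and needs the other alkenes to stay untouched: bromine transfer to an α-sulfonyl carbanion is very fast, p-methoxybenzyl oxide is a poor leaving group, C1 is quaternary so nothing can be eliminated on that side, and difluorocarbene is not expected to add to the trisubstituted and 1,1-disubstituted alkenes under these conditions.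

Step 26
Reactants: 34 p-methoxybenzyl ether
Product: 35 C4 allylic alcohol
Conditions: DDQ, CH2Cl2/pH 7 buffer, 0 °C
Reagents that add atoms: none
Why: Oxidative cleavage of a p-methoxybenzyl ether by hydride abstraction, which leaves the silyl ethers, the epoxide and the alkenes alone.

Step 27
Reactants: 35 C4 alcohol
Product: 36 C4 3-methylbut-2-enoate (bis-silyl ether)
Conditions: 3-methylbut-2-enoyl chloride, pyridine, DMAP (cat.), CH2Cl2, 0 °C to rt
Reagents that add atoms: 3-methylbut-2-enoyl chloride CC(C)=CC(Cl)=O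
Why: DMAP-catalysed acylation of the only free hydroxyl with retention at C4, using pyridine as a weak base so that the acyl group is not deconjugated.

Step 28
Reactants: 36 bis-silyl ether
Product: 37 CNP0309478.6
Conditions: Bu4NF, AcOH, THF, rt to 40 °C
Reagents that add atoms: none
Why: Buffered fluoride desilylation removes both silyl ethers, and the ester cannot migrate because no hydroxyl is adjacent to C4.

**Compound list**

1 | geraniol | CC(C)=CCC/C(C)=C/CO | starting material
2 | (2R,3R)-2,3-epoxygeraniol | CC(C)=CCC[C@@]1(C)O[C@@H]1CO | intermediate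
3 | (2R,3R)-2,3-epoxygeranyl tert-butyldimethylsilyl ether | CC(C)=CCC[C@@]1(C)O[C@@H]1CO[Si](C)(C)C(C)(C)C | intermediate
4 | (2R)-2-[(tert-butyldimethylsilyloxy)methyl]-2,6-dimethylhept-5-enal | CC(C)=CCC[C@](C=O)(C)CO[Si](C)(C)C(C)(C)C | intermediate
5 | methyl enol ether of homologated 4 (E/Z mixture, quaternary carbon S; not isolated) | CC(C)=CCC[C@](C=COC)(C)CO[Si](C)(C)C(C)(C)C | intermediate
6 | (3S)-3-[(tert-butyldimethylsilyloxy)methyl]-1,1-dimethoxy-3,7-dimethyloct-6-ene | CC(C)=CCC[C@](CC(OC)OC)(C)CO[Si](C)(C)C(C)(C)C | intermediate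
7 | (S)-epoxide of the trisubstituted alkene of 6 (quaternary carbon S) | CC1(C)O[C@H]1CC[C@](CC(OC)OC)(C)CO[Si](C)(C)C(C)(C)C | intermediate
8 | (3S,6S)-6-[(tert-butyldimethylsilyloxy)methyl]-8,8-dimethoxy-2,6-dimethyloct-1-en-3-ol | C=C(C)[C@@H](O)CC[C@](CC(OC)OC)(C)CO[Si](C)(C)C(C)(C)C | intermediate
9 | triisopropylsilyl ether of 8 | C=C(C)[C@@H](O[Si](C(C)C)(C(C)C)C(C)C)CC[C@](CC(OC)OC)(C)CO[Si](C)(C)C(C)(C)C | intermediate
10 | primary alcohol from 9 (C2–OH, C14–OTIPS, C10 dimethyl acetal) | C=C(C)[C@@H](O[Si](C(C)C)(C(C)C)C(C)C)CC[C@](CC(OC)OC)(C)CO | intermediate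
11 | neopentyl triflate of 10 (not isolated) | C=C(C)[C@@H](O[Si](C(C)C)(C(C)C)C(C)C)CC[C@](CC(OC)OC)(C)COS(=O)(=O)C(F)(F)F | intermediate
12 | C2 thioacetate (C10 dimethyl acetal, C14–OTIPS) | C=C(C)[C@@H](O[Si](C(C)C)(C(C)C)C(C)C)CC[C@](CC(OC)OC)(C)CSC(C)=O | intermediate
13 | fragment A aldehyde: S-[(2S,5S)-2,6-dimethyl-2-(2-oxoethyl)-5-(triisopropylsilyloxy)hept-6-en-1-yl] ethanethioate | C=C(C)[C@@H](O[Si](C(C)C)(C(C)C)C(C)C)CC[C@](CC=O)(C)CSC(C)=O | intermediate
14 | (4-carboxybutyl)triphenylphosphonium bromide | OC(=O)CCCC[P+](c1ccccc1)(c1ccccc1)c1ccccc1.[Br-] | starting material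
15 | 1-(tert-butyldimethylsilyloxy)propan-2-one | CC(=O)CO[Si](C)(C)C(C)(C)C | starting material
16 | (Z)-7-(tert-butyldimethylsilyloxy)-6-methylhept-5-enoic acid | OC(=O)CCC/C=C(/C)CO[Si](C)(C)C(C)(C)C | intermediate
17 | methyl (Z)-7-hydroxy-6-methylhept-5-enoate | COC(=O)CCC/C=C(/C)CO | intermediate
18 | methyl 4-[(2S,3R)-3-(hydroxymethyl)-3-methyloxiran-2-yl]butanoate | OC[C@@]1(C)O[C@H]1CCCC(=O)OC | intermediate
19 | methyl 4-[(2S,3S)-3-formyl-3-methyloxiran-2-yl]butanoate | O=C[C@@]1(C)O[C@H]1CCCC(=O)OC | intermediate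
20 | chlorohydrin from 19 (2-chloro-1-hydroxyethyl group on the oxirane, both carbinol epimers) | ClCC(O)[C@@]1(C)O[C@H]1CCCC(=O)OC | intermediate
21 | methyl 4-[(2S,3S)-3-(chloroacetyl)-3-methyloxiran-2-yl]butanoate | ClCC(=O)[C@@]1(C)O[C@H]1CCCC(=O)OC | intermediate
22 | erythro chlorohydrin, methyl 4-[(2S,3R)-3-[(1S)-2-chloro-1-hydroxyethyl]-3-methyloxiran-2-yl]butanoate (not isolated) | ClC[C@@H](O)[C@@]1(C)O[C@H]1CCCC(=O)OC | intermediate
23 | methyl 4-[(2S,3S)-3-methyl-3-[(2R)-oxiran-2-yl]oxiran-2-yl]butanoate | C1O[C@H]1[C@@]2(C)O[C@H]2CCCC(=O)OC | intermediate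
24 | diethyl phosphonite at C9 of 23 (trivalent phosphorus, C9 epimers; not isolated) | C1O[C@H]1[C@@]2(C)O[C@H]2CCC(C(=O)OC)P(OCC)OCC | intermediate
25 | methyl 2-(diethoxyphosphoryl)-4-[bis-epoxide as in 23]butanoate (C9 epimers) | C1O[C@H]1[C@@]2(C)O[C@H]2CCC(C(=O)OC)P(=O)(OCC)OCC | intermediate
26 | (E)-enoate: C9(CO2Me)=C10 with C8 and C11 cis; C2 thioacetate; C14–OTIPS; bis-epoxide; stereocentres as in the target | C=C(C)[C@@H](O[Si](C(C)C)(C(C)C)C(C)C)CC[C@](C/C=C(\CC[C@@H]1O[C@]1(C)[C@H]1CO1)C(=O)OC)(C)CSC(C)=O | intermediate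
27 | allylic alcohol (C9–CH2OH) with free C2 thiol; bis-epoxide; C14–OTIPS | C=C(C)[C@@H](O[Si](C(C)C)(C(C)C)C(C)C)CC[C@](C/C=C(\CC[C@@H]1O[C@]1(C)[C@H]1CO1)CO)(C)CS | intermediate
28 | twelve-membered hydroxy sulfide: ring C1–C2–S–C3–C4(OH)–C5/C6 cis-epoxide–C7–C8–C9(CH2OH)=C10–C11; C14–OTIPS; stereocentres as in the target | C=C(C)[C@@H](O[Si](C(C)C)(C(C)C)C(C)C)CC[C@]1(C)CSC[C@@H](O)[C@@]2(C)O[C@H]2CC/C(CO)=C\C1 | intermediate
29 | 28 with C9–CH2OTBS | C=C(C)[C@@H](O[Si](C(C)C)(C(C)C)C(C)C)CC[C@]1(C)CSC[C@@H](O)[C@@]2(C)O[C@H]2CC/C(CO[Si](C)(C)C(C)(C)C)=C\C1 | intermediate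
30 | 29 with C4 p-methoxybenzyl ether | C=C(C)[C@@H](O[Si](C(C)C)(C(C)C)C(C)C)CC[C@]1(C)CSC[C@@H](OCc3ccc(OC)cc3)[C@@]2(C)O[C@H]2CC/C(CO[Si](C)(C)C(C)(C)C)=C\C1 | intermediate
31 | twelve-membered sulfone (S,S-dioxide of 30) | C=C(C)[C@@H](O[Si](C(C)C)(C(C)C)C(C)C)CC[C@]1(C)CS(=O)(=O)C[C@@H](OCc3ccc(OC)cc3)[C@@]2(C)O[C@H]2CC/C(CO[Si](C)(C)C(C)(C)C)=C\C1 | intermediate
32 | α-bromo sulfone, bromine on C3, configuration at C3 not defined (not isolated) | C=C(C)[C@@H](O[Si](C(C)C)(C(C)C)C(C)C)CC[C@]1(C)CS(=O)(=O)C(Br)[C@@H](OCc3ccc(OC)cc3)[C@@]2(C)O[C@H]2CC/C(CO[Si](C)(C)C(C)(C)C)=C\C1 | intermediate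
33 | episulfone, thiirane 1,1-dioxide across C2–C3, trans expected (not isolated) | C=C(C)[C@@H](O[Si](C(C)C)(C(C)C)C(C)C)CC[C@]1(C)C4C(S4(=O)=O)[C@@H](OCc3ccc(OC)cc3)[C@@]2(C)O[C@H]2CC/C(CO[Si](C)(C)C(C)(C)C)=C\C1 | intermediate
34 | eleven-membered triene: E C2=C3, C4–OPMB, C5/C6 epoxide, C9–CH2OTBS, C14–OTIPS | C=C(C)[C@@H](O[Si](C(C)C)(C(C)C)C(C)C)CC[C@]1(C)/C=C/[C@@H](OCc3ccc(OC)cc3)[C@@]2(C)O[C@H]2CC/C(CO[Si](C)(C)C(C)(C)C)=C\C1 | intermediate
35 | C4 alcohol from 34 | C=C(C)[C@@H](O[Si](C(C)C)(C(C)C)C(C)C)CC[C@]1(C)/C=C/[C@@H](O)[C@@]2(C)O[C@H]2CC/C(CO[Si](C)(C)C(C)(C)C)=C\C1 | intermediate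
36 | C4 3-methylbut-2-enoate of 35 | C=C(C)[C@@H](O[Si](C(C)C)(C(C)C)C(C)C)CC[C@]1(C)/C=C/[C@@H](OC(=O)C=C(C)C)[C@@]2(C)O[C@H]2CC/C(CO[Si](C)(C)C(C)(C)C)=C\C1 | intermediate
37 | CNP0309478.6 | C=C(C)[C@@H](O)CC[C@]1(C)/C=C/[C@@H](OC(=O)C=C(C)C)[C@@]2(C)O[C@H]2CC/C(CO)=C\C1 | target

**Totals**

Total step count: 28 (fragment A steps 1–10, fragment B steps 11–18, union and end game steps 19–28).
Longest linear sequence: 20 steps (1–10, then 19–28).

**Steps most likely to fail**

1. Step 25 (ring contraction). E1cB loss of the C4 p-methoxybenzyloxy group from the C3 carbanion may outrun bromination and 1,3-elimination, and the episulfone may collapse partly to the Z alkene. Fallback, from 31 back to 35: treat 31 with t-BuOK (THF, −78 to 0 °C) to expel the ether on purpose and give the twelve-membered vinyl sulfone F1. Nucleophilic epoxidation with t-BuOOLi (THF, −20 °C) would give the α,β-epoxy sulfone F2. LiOt-Bu (THF, rt) then triggers the epoxy-Ramberg–Bäcklund reaction: the C2 carbanion opens the oxirane at C3, SO2 is lost, and the eleven-membered allylic alcohol F3 forms as a C4 epimer mixture. Dess–Martin oxidation to the enone F4 and chelation-controlled reduction with Zn(BH4)2 (Et2O, −20 °C) should give 35, where the route continues with step 27.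

2. Step 21 (macrocyclisation). Intermolecular thioether formation and disulfide formation may outrun the twelve-membered ring closure. Fallback, from 12 and 23 back to 30, making the sulfide between two molecules and closing the ring at C9=C10 instead:
   - K2CO3 in degassed MeOH frees the thiolate of 12, which opens the terminal epoxide of 23 to give the acyclic hydroxy sulfide F5.
   - NaH and 4-methoxybenzyl chloride give the C4 ether F6.
   - LiN(i-Pr)2, then ClP(OEt)2, then dry air give the phosphonate F7 with the sulfide kept.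
   - PPTS in wet acetone frees the aldehyde F8.
   - LiCl and i-Pr2NEt in MeCN at high dilution close the ring by intramolecular Horner–Wadsworth–Emmons reaction to the macrocyclic enoate F9.
   - i-Bu2AlH gives the allylic alcohol F10, and TBSCl with imidazole returns to 30.

3. Step 18 (C-phosphinylation). The enolate may be phosphinylated on oxygen, and chloride or the enolate may open the terminal epoxide during warming. Fallback, from 23 and 13 back to 26 without a phosphonate: the lithium enolate of 23 (LiN(i-Pr)2, THF, −78 °C) is added to aldehyde 13 to give the β-hydroxy ester F11 as a diastereomer mixture. Mesylation (MsCl, Et3N, CH2Cl2, 0 °C) gives the mesylate F12, and E1cB elimination with i-Pr2NEt at 40 °C should give the thermodynamically favoured E enoate 26.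

Further compounds
F1 | step 25 | twelve-membered vinyl sulfone (C3=C4, geometry not defined) | C=C(C)[C@@H](O[Si](C(C)C)(C(C)C)C(C)C)CC[C@]1(C)CS(=O)(=O)C=C[C@@]2(C)O[C@H]2CC/C(CO[Si](C)(C)C(C)(C)C)=C\C1
F2 | step 25 | α,β-epoxy sulfone (oxirane across C3–C4, configuration not defined) | C=C(C)[C@@H](O[Si](C(C)C)(C(C)C)C(C)C)CC[C@]1(C)CS(=O)(=O)C3OC3[C@@]2(C)O[C@H]2CC/C(CO[Si](C)(C)C(C)(C)C)=C\C1
F3 | step 25 | eleven-membered allylic alcohol, C4 epimer mixture | C=C(C)[C@@H](O[Si](C(C)C)(C(C)C)C(C)C)CC[C@]1(C)/C=C/C(O)[C@@]2(C)O[C@H]2CC/C(CO[Si](C)(C)C(C)(C)C)=C\C1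
F4 | step 25 | eleven-membered C4 enone | C=C(C)[C@@H](O[Si](C(C)C)(C(C)C)C(C)C)CC[C@]1(C)/C=C/C(=O)[C@@]2(C)O[C@H]2CC/C(CO[Si](C)(C)C(C)(C)C)=C\C1
F5 | step 21 | acyclic hydroxy sulfide (C10 dimethyl acetal, C9 methyl ester chain) | C=C(C)[C@@H](O[Si](C(C)C)(C(C)C)C(C)C)CC[C@](CC(OC)OC)(C)CSC[C@@H](O)[C@@]1(C)O[C@H]1CCCC(=O)OC
F6 | step 21 | C4 p-methoxybenzyl ether of F5 | C=C(C)[C@@H](O[Si](C(C)C)(C(C)C)C(C)C)CC[C@](CC(OC)OC)(C)CSC[C@@H](OCc1ccc(OC)cc1)[C@@]2(C)O[C@H]2CCCC(=O)OC
F7 | step 21 | C9 diethyl phosphonate of F6 | C=C(C)[C@@H](O[Si](C(C)C)(C(C)C)C(C)C)CC[C@](CC(OC)OC)(C)CSC[C@@H](OCc1ccc(OC)cc1)[C@@]2(C)O[C@H]2CCC(C(=O)OC)P(=O)(OCC)OCC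
F8 | step 21 | C10 aldehyde from F7 | C=C(C)[C@@H](O[Si](C(C)C)(C(C)C)C(C)C)CC[C@](CC=O)(C)CSC[C@@H](OCc1ccc(OC)cc1)[C@@]2(C)O[C@H]2CCC(C(=O)OC)P(=O)(OCC)OCC
F9 | step 21 | twelve-membered sulfide with C9 methyl ester (enoate) | C=C(C)[C@@H](O[Si](C(C)C)(C(C)C)C(C)C)CC[C@]1(C)CSC[C@@H](OCc3ccc(OC)cc3)[C@@]2(C)O[C@H]2CC/C(C(=O)OC)=C\C1
F10 | step 21 | twelve-membered sulfide with C9–CH2OH and C4–OPMB | C=C(C)[C@@H](O[Si](C(C)C)(C(C)C)C(C)C)CC[C@]1(C)CSC[C@@H](OCc3ccc(OC)cc3)[C@@]2(C)O[C@H]2CC/C(CO)=C\C1
F11 | step 18 | β-hydroxy ester (aldol adduct of 23 and 13, diastereomer mixture) | C=C(C)[C@@H](O[Si](C(C)C)(C(C)C)C(C)C)CC[C@](CC(O)C(CC[C@@H]1O[C@]1(C)[C@H]1CO1)C(=O)OC)(C)CSC(C)=O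
F12 | step 18 | mesylate of F11 | C=C(C)[C@@H](O[Si](C(C)C)(C(C)C)C(C)C)CC[C@](CC(OS(C)(=O)=O)C(CC[C@@H]1O[C@]1(C)[C@H]1CO1)C(=O)OC)(C)CSC(C)=O
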